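**Retrosynthetic overview**
- Last step: one acid treatment removes three MOM ethers and a temporary tert-butoxycarbonyl group at C3 from a (2S)-flavanone-3-carboxylate.
- Key disconnection: ring C is opened at C3–C4 and at O1–C2 together. This gives a 3-geranyl-6-hydroxy-2,4-bis(MOM)benzaldehyde (ring A, C4 at the aldehyde level) and a tert-butyl 3-arylpropiolate (ring B with C2 and C3 as an alkyne). Forward, a rhodium-catalysed ynoate hydroacylation forms C3–C4, and a cinchona-thiourea oxa-Michael closure in the same flask forms O1–C2 and sets C2.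
- Enabling feature: in ring A the phenolic O1 (on C8a) is ortho to C4a, the carbon that bears C4 (a salicyl unit). Its OH steers the metal into the aldehyde C–H bond and then attacks C2, and C3, being α to the C4 ketone, can carry a removable ester. MOM groups on the C5 and C7 oxygens leave O1 as the only oxygen able to close, which fixes geranyl at C6.
- Building blocks: phloroglucinol → bis-MOM ether → lithiation between the MOM ethers and geranylation → ortho-formylation beside the free OH; 3-hydroxy-4,5-dimethoxybenzaldehyde → MOM ether → Corey–Fuchs homologation trapped with Boc2O.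
- Ring order: rings A and B are bought as arenes; ring C is the only ring made, in the key step.

Key step: step 7

Assumption: the 9-amino(9-deoxy)epi-quinidine thiourea is taken as the pseudoenantiomer that delivers the 2S series; the quinine-derived catalyst is the remedy if the facial sense is the opposite.

Step 1
Reactants: 1 phloroglucinol (benzene-1,3,5-triol)
Product: 2 3,5-bis(methoxymethoxy)phenol
Conditions: NaH (2.0 equiv), MOMCl (2.0 equiv), THF/DMF, 0 °C to rt; chromatography removes the mono- and tris-ethers
Reagents that add atoms: chloromethyl methyl ether (MOMCl), COCCl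
Why: Williamson-type O-alkylation of the phenoxide; the three hydroxyls are equivalent, so two equivalents of reagent should give the bis-ether as the main part of a separable statistical mixture and leave free the oxygen that later becomes O1.

Step 2
Reactants: 2 3,5-bis(methoxymethoxy)phenol; 3 geranyl bromide ((2E)-1-bromo-3,7-dimethylocta-2,6-diene)
Product: 5 4-[(2E)-3,7-dimethylocta-2,6-dien-1-yl]-3,5-bis(methoxymethoxy)phenol, via dilithio species 4 (not isolated)
Conditions: n-BuLi (2.2 equiv), TMEDA, THF, 0 °C to rt; CuI (10 mol %), then 3 (1.0 equiv), −78 to 0 °C; aqueous work-up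
Reagents that add atoms: none
Why: Directed ortho-metalation followed by allylic substitution; after deprotonation of the phenol the C–H flanked by two coordinating MOM ethers should be metalated in preference to the positions next to the weakly directing O–Li group, and attack at the primary carbon of the bromide (the other terminus would create a quaternary centre) keeps the E alkene.

Step 3
Reactants: 5 4-[(2E)-3,7-dimethylocta-2,6-dien-1-yl]-3,5-bis(methoxymethoxy)phenol
Product: 6 3-[(2E)-3,7-dimethylocta-2,6-dien-1-yl]-6-hydroxy-2,4-bis(methoxymethoxy)benzaldehyde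
Conditions: MgCl2 (2 equiv), Et3N (4 equiv), paraformaldehyde (6 equiv), MeCN, 75 °C
Reagents that add atoms: formaldehyde (as paraformaldehyde), C=O
Why: Casnati–Skattebøl ortho-formylation; the magnesium phenoxide delivers formaldehyde to the position next to the OH (the only free ring positions are the two equivalent ones ortho to it) and a second formaldehyde oxidises the benzylic alkoxide by hydride transfer, so the free OH ends up ortho to CHO and remote from geranyl.

Step 4
Reactants: 7 3-hydroxy-4,5-dimethoxybenzaldehyde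
Product: 8 3,4-dimethoxy-5-(methoxymethoxy)benzaldehyde
Conditions: NaH (1.1 equiv), MOMCl (1.2 equiv), THF/DMF, 0 °C to rt
Reagents that add atoms: chloromethyl methyl ether (MOMCl), COCCl
Why: Williamson-type O-alkylation of the single phenol, masking it against the organolithium of step 6 with a group that leaves in the final acid step.

Step 5
Reactants: 8 3,4-dimethoxy-5-(methoxymethoxy)benzaldehyde
Product: 9 5-(2,2-dibromoethenyl)-1,2-dimethoxy-3-(methoxymethoxy)benzene
Conditions: CBr4 (2 equiv), PPh3 (4 equiv), CH2Cl2, 0 °C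
Reagents that add atoms: carbon tetrabromide, BrC(Br)(Br)Br
Why: First stage of the Corey–Fuchs reaction, a Wittig-type olefination of the aldehyde by the dibromomethylene ylide formed in the flask.

Step 6
Reactants: 9 5-(2,2-dibromoethenyl)-1,2-dimethoxy-3-(methoxymethoxy)benzene
Product: 11 tert-butyl 3-[3,4-dimethoxy-5-(methoxymethoxy)phenyl]prop-2-ynoate, via lithium acetylide 10 (not isolated)
Conditions: n-BuLi (2.1 equiv), THF, −78 °C; then Boc2O (1.2 equiv), −78 to 0 °C; aqueous work-up
Reagents that add atoms: di-tert-butyl dicarbonate (Boc2O), CC(C)(C)OC(=O)OC(=O)OC(C)(C)C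
Why: Second stage of the Corey–Fuchs reaction (bromine–lithium exchange, Fritsch–Buttenberg–Wiechell rearrangement, deprotonation) gives the lithium acetylide, whose C-acylation by Boc2O installs the tert-butyl ester that later controls both regiochemistry and enantioselectivity.

Step 7
Reactants: 6 3-[(2E)-3,7-dimethylocta-2,6-dien-1-yl]-6-hydroxy-2,4-bis(methoxymethoxy)benzaldehyde; 11 tert-butyl 3-[3,4-dimethoxy-5-(methoxymethoxy)phenyl]prop-2-ynoate
Product: 13 tert-butyl (2S)-2-[3,4-dimethoxy-5-(methoxymethoxy)phenyl]-6-[(2E)-3,7-dimethylocta-2,6-dien-1-yl]-5,7-bis(methoxymethoxy)-4-oxo-3,4-dihydro-2H-chromene-3-carboxylate (C3 epimer/enol mixture), via alkylidene β-keto ester 12 (not isolated)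
Conditions: [Rh(cod)(OMe)]2 (2.5 mol %), 1,1'-bis(diphenylphosphino)ferrocene (5.5 mol %), 11 (1.2 equiv), toluene, 60 °C; then −25 °C, 9-amino(9-deoxy)epi-quinidine N-[3,5-bis(trifluoromethyl)phenyl]thiourea (10 mol %), 48 h; AcOH quench, silica filtration
Reagents that add atoms: none
Why: Proposed new method: the free OH of 6 binds monovalent rhodium as an aryloxide and delivers it into the aldehyde C–H bond, giving a five-membered acyl hydride chelate of trivalent rhodium that resists decarbonylation; syn-hydrometalation of ynoate 11 puts the hydride on the aryl-bearing β-carbon and the metal on the ester-bearing α-carbon, and C–C reductive elimination forms the C3–C4 bond and releases alkylidene 12. The closest known chemistry is the rhodium-catalysed hydroacylation of alkynes by salicylaldehydes, including its racemic tandem oxa-Michael closure to chromanones, joined here to the known cinchona-thiourea cyclisation of isolated 2-hydroxyaryl alkylidene β-keto esters; new are the ynoate as hydroacylation partner and the enantioselective relay in one flask. At −25 °C the thiourea hydrogen-bonds the β-keto ester of 12 while the quinuclidine deprotonates the phenol, and ring C closes by a 6-endo-trig oxa-Michael addition that forms the O1–C2 bond. C2 is the only lasting new stereocentre and is set as S by the catalyst, which holds the alkylidene so that the phenoxide reaches one face of C2; C3 is a labile β-keto ester centre that is erased in step 8. The step needs regiocontrol in the hydrometalation, secured by the conjugating ester that directs hydride to the β-carbon; chemoselectivity for the alkyne over the trisubstituted geranyl alkenes, which insert far more slowly; a single cyclising oxygen, secured by the MOM groups on the other ortho and the para oxygen; and no racemic closure before the chiral catalyst arrives, for which a base-free rhodium precatalyst and a moderate first-stage temperature are chosen.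

Step 8
Reactants: 13 tert-butyl (2S)-2-[3,4-dimethoxy-5-(methoxymethoxy)phenyl]-6-[(2E)-3,7-dimethylocta-2,6-dien-1-yl]-5,7-bis(methoxymethoxy)-4-oxo-3,4-dihydro-2H-chromene-3-carboxylate
Product: 15 (2S)-6-[(2E)-3,7-dimethylocta-2,6-dien-1-yl]-5,7-dihydroxy-2-(3-hydroxy-4,5-dimethoxyphenyl)-2,3-dihydro-4H-chromen-4-one (CNP0228243.1), via β-keto acid 14 (not isolated)
Conditions: conc. aq. HCl (to 3 mol/L), iPrOH/THF (1:1), 45 °C; neutral aqueous work-up
Reagents that add atoms: none
Why: Acid solvolysis of the three MOM acetals and alkyl–oxygen fission of the tert-butyl ester should give β-keto acid 14, which loses CO2 through the cyclic enol pathway; no base is present, so the retro-oxa-Michael opening that would scramble C2 is avoided, and isopropanol traps the formaldehyde equivalent without esterifying 14 at a competitive rate.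

**Compound list**
1 | phloroglucinol (benzene-1,3,5-triol) | Oc1cc(O)cc(O)c1 | starting material
2 | 3,5-bis(methoxymethoxy)phenol | COCOc1cc(O)cc(OCOC)c1 | intermediate
3 | geranyl bromide, (2E)-1-bromo-3,7-dimethylocta-2,6-diene | BrC/C=C(\C)CCC=C(C)C | starting material
4 | lithium 4-lithio-3,5-bis(methoxymethoxy)phenolate | [Li]Oc1cc(OCOC)c([Li])c(OCOC)c1 | intermediate
5 | 4-[(2E)-3,7-dimethylocta-2,6-dien-1-yl]-3,5-bis(methoxymethoxy)phenol | COCOc1cc(O)cc(OCOC)c1C/C=C(\C)CCC=C(C)C | intermediate
6 | 3-[(2E)-3,7-dimethylocta-2,6-dien-1-yl]-6-hydroxy-2,4-bis(methoxymethoxy)benzaldehyde | O=Cc1c(O)cc(OCOC)c(C/C=C(\C)CCC=C(C)C)c1OCOC | intermediate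
7 | 3-hydroxy-4,5-dimethoxybenzaldehyde | COc1cc(C=O)cc(O)c1OC | starting material
8 | 3,4-dimethoxy-5-(methoxymethoxy)benzaldehyde | COCOc1cc(C=O)cc(OC)c1OC | intermediate
9 | 5-(2,2-dibromoethenyl)-1,2-dimethoxy-3-(methoxymethoxy)benzene | COCOc1cc(C=C(Br)Br)cc(OC)c1OC | intermediate
10 | lithium [3,4-dimethoxy-5-(methoxymethoxy)phenyl]ethynide | [Li]C#Cc1cc(OC)c(OC)c(OCOC)c1 | intermediate
11 | tert-butyl 3-[3,4-dimethoxy-5-(methoxymethoxy)phenyl]prop-2-ynoate | COCOc1cc(C#CC(=O)OC(C)(C)C)cc(OC)c1OC | intermediate
12 | tert-butyl (2Z)-3-[3,4-dimethoxy-5-(methoxymethoxy)phenyl]-2-{3-[(2E)-3,7-dimethylocta-2,6-dien-1-yl]-6-hydroxy-2,4-bis(methoxymethoxy)benzoyl}prop-2-enoate | COCOc1cc(/C=C(/C(=O)c2c(O)cc(OCOC)c(C/C=C(\C)CCC=C(C)C)c2OCOC)C(=O)OC(C)(C)C)cc(OC)c1OC | intermediate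
13 | tert-butyl (2S)-2-[3,4-dimethoxy-5-(methoxymethoxy)phenyl]-6-[(2E)-3,7-dimethylocta-2,6-dien-1-yl]-5,7-bis(methoxymethoxy)-4-oxo-3,4-dihydro-2H-chromene-3-carboxylate (C3 not defined) | COCOc1cc([C@@H]2C(C(=O)OC(C)(C)C)C(=O)c3c(cc(OCOC)c(C/C=C(\C)CCC=C(C)C)c3OCOC)O2)cc(OC)c1OC | intermediate
14 | (2S)-6-[(2E)-3,7-dimethylocta-2,6-dien-1-yl]-5,7-dihydroxy-2-(3-hydroxy-4,5-dimethoxyphenyl)-4-oxo-3,4-dihydro-2H-chromene-3-carboxylic acid (C3 not defined) | COc1cc([C@@H]2C(C(=O)O)C(=O)c3c(cc(O)c(C/C=C(\C)CCC=C(C)C)c3O)O2)cc(O)c1OC | intermediate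
15 | (2S)-6-[(2E)-3,7-dimethylocta-2,6-dien-1-yl]-5,7-dihydroxy-2-(3-hydroxy-4,5-dimethoxyphenyl)-2,3-dihydro-4H-chromen-4-one | COc1cc([C@@H]2CC(=O)c3c(cc(O)c(C/C=C(\C)CCC=C(C)C)c3O)O2)cc(O)c1OC | target

**Totals**
Total step count: 8. Longest linear sequence: 5 steps (steps 1, 2, 3, 7, 8 or steps 4, 5, 6, 7, 8).

**Steps most likely to fail**

Step 7 (Proposed new method). What may go wrong: hydride delivery to the wrong alkyne carbon, which gives a 1,4-dicarbonyl isomer that cannot close; uncatalysed closure of 12 during the rhodium stage, which lowers the enantiomeric purity; slow C–H insertion at the doubly ortho-substituted aldehyde.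

Step 8. What may go wrong: acid-promoted addition of the freed C5 or C7 hydroxyl to the neighbouring geranyl alkene (chroman formation); incomplete ester cleavage; ring opening and re-closure that erodes C2 or moves the side chain to C8. The fallback sets out from 13 and returns at 15, replacing the protic global step by a staged sequence without Brønsted acid in solution. Silica gel in toluene at 100 °C should cleave the tert-butyl ester to (2S)-2-[3,4-dimethoxy-5-(methoxymethoxy)phenyl]-6-[(2E)-3,7-dimethylocta-2,6-dien-1-yl]-5,7-bis(methoxymethoxy)-4-oxo-3,4-dihydro-2H-chromene-3-carboxylic acid F1, which should decarboxylate in the hot suspension to (2S)-2-[3,4-dimethoxy-5-(methoxymethoxy)phenyl]-6-[(2E)-3,7-dimethylocta-2,6-dien-1-yl]-5,7-bis(methoxymethoxy)-2,3-dihydro-4H-chromen-4-one F2. TMSOTf and 2,2'-bipyridyl in CH2Cl2 at 0 °C should then convert the three aryl MOM ethers into (2S)-2-{3,4-dimethoxy-5-[(trimethylsilyl)oxy]phenyl}-6-[(2E)-3,7-dimethylocta-2,6-dien-1-yl]-5,7-bis[(trimethylsilyl)oxy]-2,3-dihydro-4H-chromen-4-one F3, which aqueous work-up should hydrolyse to 15.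

Step 2. What may go wrong: competing metalation next to the lithium phenoxide; sluggish second deprotonation of the electron-rich phenoxide; O-allylation of the phenoxide. The fallback sets out from 2 and returns at 5, replacing the dianion by a silyl-blocked monoanion. Silylation (TIPSCl, imidazole, DMF) should give [3,5-bis(methoxymethoxy)phenoxy]tri(propan-2-yl)silane F4. n-BuLi (1.1 equiv, THF, 0 °C) should then metalate only between the MOM ethers, because the bulky, non-coordinating silyl ether shields its own ortho positions, giving {2,6-bis(methoxymethoxy)-4-[tri(propan-2-yl)silyloxy]phenyl}lithium F5. CuI-catalysed coupling with 3 should give {4-[(2E)-3,7-dimethylocta-2,6-dien-1-yl]-3,5-bis(methoxymethoxy)phenoxy}tri(propan-2-yl)silane F6, and tetrabutylammonium fluoride in THF at 0 °C should return phenol 5.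

**Further compounds**
F1 | step 8 | (2S)-2-[3,4-dimethoxy-5-(methoxymethoxy)phenyl]-6-[(2E)-3,7-dimethylocta-2,6-dien-1-yl]-5,7-bis(methoxymethoxy)-4-oxo-3,4-dihydro-2H-chromene-3-carboxylic acid (C3 not defined) | COCOc1cc([C@@H]2C(C(=O)O)C(=O)c3c(cc(OCOC)c(C/C=C(\C)CCC=C(C)C)c3OCOC)O2)cc(OC)c1OC
F2 | step 8 | (2S)-2-[3,4-dimethoxy-5-(methoxymethoxy)phenyl]-6-[(2E)-3,7-dimethylocta-2,6-dien-1-yl]-5,7-bis(methoxymethoxy)-2,3-dihydro-4H-chromen-4-one | COCOc1cc([C@@H]2CC(=O)c3c(cc(OCOC)c(C/C=C(\C)CCC=C(C)C)c3OCOC)O2)cc(OC)c1OC
F3 | step 8 | (2S)-2-{3,4-dimethoxy-5-[(trimethylsilyl)oxy]phenyl}-6-[(2E)-3,7-dimethylocta-2,6-dien-1-yl]-5,7-bis[(trimethylsilyl)oxy]-2,3-dihydro-4H-chromen-4-one | COc1cc([C@@H]2CC(=O)c3c(cc(O[Si](C)(C)C)c(C/C=C(\C)CCC=C(C)C)c3O[Si](C)(C)C)O2)cc(O[Si](C)(C)C)c1OC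
F4 | step 2 | [3,5-bis(methoxymethoxy)phenoxy]tri(propan-2-yl)silane | COCOc1cc(O[Si](C(C)C)(C(C)C)C(C)C)cc(OCOC)c1
F5 | step 2 | {2,6-bis(methoxymethoxy)-4-[tri(propan-2-yl)silyloxy]phenyl}lithium | [Li]c1c(OCOC)cc(O[Si](C(C)C)(C(C)C)C(C)C)cc1OCOC
F6 | step 2 | {4-[(2E)-3,7-dimethylocta-2,6-dien-1-yl]-3,5-bis(methoxymethoxy)phenoxy}tri(propan-2-yl)silane | COCOc1cc(O[Si](C(C)C)(C(C)C)C(C)C)cc(OCOC)c1C/C=C(\C)CCC=C(C)C
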